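## Structural features

The target 28 is a C20 dibromo triol of three carbocycles: a trans-fused hydrindane (five-membered ring B, six-membered ring C) whose C3 is joined through a secondary carbinol carbon C1′ to C1″ of a 4-bromo-1-hydroxy-3,3-dimethylcyclohexane (ring A). The locants used below are those of the hydrindane (C3 side-chain CH, C3a ring-fusion CH, C4 tertiary carbinol, C7 CHBr, C7a methyl-bearing quaternary carbon), C1′ for the linking carbinol and C1″–C6″ for ring A (C1″ carbinol, C3″ CMe2, C4″ CHBr), and β denotes the face of the C7a methyl group. Seven of the eight stereocentres are contiguous (C7, C7a, C3a, C4, C3, C1′, C1″), whereas C4″ lies across ring A with no stereocentre between it and the others. In ring C the C7 bromine is equatorial and β, the C4 hydroxyl is axial and syn to the angular methyl, and C3a–H is α, so the ring B bonds at C7a and C3a are trans and the C3 side chain is α. Both bromides are secondary and neopentylic (elimination and 1,2-shift are easier than substitution), the tertiary alcohols dehydrate under acid, the C1′/C1″ diol can undergo a pinacol shift, and any intermediate with a C4 carbonyl can epimerise C3a to the cis-hydrindane. The real difficulty lies in the quaternary C7a flanked by stereocentres within a trans ring fusion, in making the C7–Br bond at a neopentylic carbon, and in controlling ring A (C1″, C4″) from a remote chiral core. The key step uses the fact that in ring C the quaternary C7a and the CH C3a are adjacent and carry trans ring B arms while the neighbouring C7 bears a heteroatom, so that C7–C7a and C3a–C4 map onto a [4+2] union of an (E)-α-methyl enal (C7a, C3a, formyl carbon = C1, ester arm = C3 and C1′) with a 1-oxygenated butadiene (C7, C6, C5, C4).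

## Logic of the disconnections

28 ⇒ 26 (through 27). No skeletal bond is cut. The C1′ and C1″ oxygens are tied into a cyclic carbonate and the C4 oxygen is silylated, because the carbonate is the internal nucleophile of the ring A closure and the silyl ether keeps the C4 hydroxyl from capturing the C1″ cation. The forward unmasking must spare two bromides and must not expose the free diol to strong acid.

26 ⇒ 25. The C2″–C3″ bond, the C4″–Br bond and the C1″–O bond are cut together. A 4-bromo-3,3-dimethylcyclohexane is the signature of a bromonium-initiated diene cyclisation, and cutting here removes ring A with two stereocentres and leaves an open dienyl chain. The forward step must choose one face of a remote trisubstituted alkene by reagent control and must trap the C1″ cation from the axial direction.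

25 ⇒ 24 ⇒ 23. The C1′–H bond is removed (carbinol back to ketone) and the carbonate is taken off. Addition of a carbon nucleophile to a C1′ aldehyde would give the wrong Felkin–Anh epimer, whereas hydride addition to the C1′ ketone gives the required one. The demand is a 1,2-selective, Felkin-selective reduction of a hindered α-methylene ketone.

23 ⇒ 19 + 22, and 22 ⇒ 21 ⇒ 20. The C1′–C1″ bond is cut, dividing the skeleton into a C12 bicyclic acyl unit and a C8 dienyl nucleophile. The forward acyl substitution must stop at the ketone, and the vinyl anion must be formed at the less substituted α-carbon of 20.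

19 ⇒ 18 ⇒ 17 ⇒ 16. The C7–Br bond is exchanged for a C7–O bond of opposite configuration, with protecting-group and acyl adjustments. The inverted oxygen is exactly what the cycloaddition delivers, and it sits axially in the bicycle. The forward step is an SN2 displacement at a neopentylic carbon, the most demanding functional-group change of the route.

16 ⇒ 15 ⇒ 14. The C4–CH3 bond is cut, leaving a C4 ketone. The syn-axial C7a methyl should force the nucleophile into the equatorial position and so set the axial hydroxyl. The forward step must select the ketone over the ester and must not enolise towards C3a.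

14 ⇒ 13 ⇒ 12. The C4 oxygen is removed back to a methylene group next to the C5=C6 alkene, which is the alkene left by the cycloaddition. The forward step must oxidise C4 and not C7 or, after allylic transposition, C6.

12 ⇒ 11. The C2–C3 bond of ring B is cut between an ester α-carbon and a primary iodide. Because the two arms are already trans, the 5-exo-tet closure can only give the trans fusion, and C3 is epimerisable to the required configuration. The forward step tolerates no other enolisable or nucleophilic group, which is why the acetate is exchanged for a silyl ether beforehand.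

11 ⇒ 10 ⇒ 8 ⇒ 7 ⇒ 6 ⇒ 5. The C1–C2 bond is cut (one-carbon extension of the formyl group) and the oxygen protecting group is exchanged. The forward methylenation must come before acetate cleavage to avoid retro-aldol opening, and the hydroboration must choose the vinyl group over the ring alkene.

5 ⇒ 3 + 4. The C7–C7a and C3a–C4 bonds are cut. This removes ring C and three stereocentres at once and leaves two small achiral partners. The forward step needs catalyst control of the enal face, endo orientation of the formyl group and ortho regiochemistry.

3 ⇒ 1 + 2. The trisubstituted C=C bond is cut into two terminal alkenes. The forward cross-metathesis must give the E isomer and must not move the β,γ-alkene of the ester partner into conjugation.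

## Other disconnections considered

Alternative 1: The cut is through ring A at C2″–C3″ together with C4″–Br and C1″–O, leading from the spiro carbonate A1 back to the open dienyl tert-butyl carbonate A2. In the forward sense an electrophilic bromine source under chiral Lewis-base control would brominate the prenyl alkene, the 1,1-disubstituted alkene would close the ring, and the carbonate would trap the cation.
- In its favour: the labile ring A bromide is introduced as late as possible, the plan is convergent, the carbonate fixes the C1″ oxygen and protects the diol in one event, and reagent control is the only realistic way to reach C4″, which no stereocentre of the core can influence.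
- Against it: as a strategy for the whole molecule it leaves the hydrindane, with five contiguous stereocentres, the quaternary carbon and the C7 bromide, unaddressed. The cyclisation is also stepwise and cationic, so proton loss and capture on the wrong face of C1″ are open channels.
- Comparison: on ring A this alternative is the better idea and is not a competitor. The chosen route adopts it as step 20, so that A1 is identical with 26 and A2 with 25, and the two plans are equal in step count after the hydrindane. The chosen key step is a concerted cycloaddition that sets three stereocentres in the second step, where failure costs little, whereas a plan resting on the last C–C bond carries its main risk at the end.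

Alternative 2: The cut is the C2–C3 bond of ring B, made by ring contraction. The α′-diazo enone A4, a decalin derived from (S)-Wieland–Miescher ketone A5, would on photolysis in an alcohol undergo Wolff rearrangement to the hydrindene ester A3.
- In its favour: A5 is available in quantity in either enantiomeric form, so the quaternary centre comes from a proven source and no asymmetric catalysis on a trisubstituted dienophile is needed; on this point the alternative is the better plan. The C7 oxygen is present from the start, the trans fusion can be set by established reduction of the enone, and the Wolff contraction delivers the C3 ester carbon directly.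
- Against it: A5 must be extensively refunctionalised before the key step (C4 carbinol with defined configuration at the γ-position of the enone, enone transposition, diazo transfer next to the ring fusion). A3 is a β,γ-unsaturated ester whose C3 centre is both allylic and α to the carbonyl and could be lost by conjugation. The C7 ketone would have to be reduced to the axial alcohol against the usual preference of small hydrides before an invertive bromination.
- Comparison: both plans arrive at the same ester-substituted trans-hydrindane and both form the same C2–C3 bond, so they are equal in target-relevant structure at that stage. Mechanistically the carbene/ketene sequence is robust but creates only one stereocentre, whereas the cycloaddition creates three and places the C7 oxygen in the axial orientation that the later inversion needs. In step economy the chosen plan should be clearly shorter, since the ring C cyclohexene is in hand after two steps from commercial materials.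

Alternative 3: The cut is the C5–C6 bond of ring C. Anodic oxidation of the silyl enol ether in the cyclopentane A7 would give a radical cation that is attacked by the neighbouring 2-substituted allylsilane, closing ring C to the hydrindanone A6.
- In its favour: two nucleophilic carbons are joined under mild, reagent-free conditions, and the new bond lies away from all stereocentres. The product carries a ketone at C7 and an exocyclic methylene at C4, exactly where the heteroatoms are needed. A single hydration of the methylene group could install the C4 methyl carbinol, which is more direct than the oxidation, hydrogenation and methyl addition of the chosen plan; on this point the alternative is the better.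
- Against it: the stereochemical burden is moved to A7, a cyclopentane with a quaternary centre and two further adjacent stereocentres, whose enantioselective synthesis is the harder problem and is not solved by the key step. Closing a six-membered ring across trans arms of a cyclopentane is strained, so solvent capture or desilylation of the radical cation could compete. The C7 ketone must again be reduced to the axial alcohol, and the face of hydration at C4 is uncertain.
- Comparison: structurally the alternative closes ring C onto ring B, while the chosen plan closes ring B onto ring C. Its key step is stereochemically safer because it sets nothing, but for the same reason it contributes less. In step economy it is unlikely to match a two-step entry to ring C, while in the handling of C4 it is the better and in the need for an invertive bromination at C7 it is the equal of the chosen plan.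

Key step: step 2

Assumption: commercial 1-acetoxybuta-1,3-diene is sold as a mixture of geometric isomers; only the E isomer 4 is a competent diene, so the mixture is used in excess and the Z isomer is left behind.
Assumption: for step 20 the antipode of the thiophosphoramide catalyst is the one that delivers bromine to the Si face of the alkene CH carbon (future C4″); the sense of induction cannot be transferred with certainty from aryl-terminated substrates.

## Steps

Step 1
Reactants: 1 methacrolein, 2 methyl but-3-enoate
Product: 3 methyl (E)-4-methyl-5-oxopent-3-enoate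
Conditions: second-generation Hoveyda–Grubbs catalyst RuCl2(H2IMes)(=CH-C6H4-2-OiPr) (5 mol %), 1 (4 equiv), CH2Cl2, 40 °C
Reagents that add atoms: none
Why: Olefin cross-metathesis; the slowly homodimerising 1,1-disubstituted enal is used in excess, ethene is lost, and the trisubstituted enal should form as the thermodynamically preferred E isomer (formyl trans to the ester-bearing chain).

Step 2
Reactants: 3 methyl (E)-4-methyl-5-oxopent-3-enoate, 4 (E)-buta-1,3-dien-1-yl acetate
Product: 5 methyl 2-[(1S,5R,6S)-5-acetoxy-6-formyl-6-methylcyclohex-3-en-1-yl]acetate
Conditions: (S)-B-(o-tolyl)oxazaborolidine from (S)-α,α-diphenylprolinol (20 mol %), Tf2NH (18 mol %), 4 (3 equiv), CH2Cl2, −78 → −40 °C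
Reagents that add atoms: none
Why: The cationic oxazaborolidinium binds the formyl oxygen of 3 (with the formyl C–H···O contact typical of α-substituted enals) and lowers the LUMO of the s-trans enal, which reacts as the two-electron partner with 4 as the four-electron partner in a concerted, asynchronous [4+2] cycloaddition; the closest known reaction type is the oxazaborolidinium-catalysed Diels–Alder reaction of α-substituted enals with 1-oxygenated butadienes. Ring C is closed in this intermolecular [4+2] mode, C7–C7a and C3a–C4 being formed in the same event. The absolute configuration at C7a and C3a is set by the catalyst, whose phenyl group covers one face of the bound enal so that the diene should add to the Re face of the α-carbon. The C7a/C3a relationship follows from suprafacial addition to the E alkene, which places the formyl carbon and the ester arm trans and so fixes the later trans ring fusion. C7 is set by the endo rule: with the boron-bound formyl group under the diene, the acetoxy group of the E diene ends up cis to formyl and trans to methyl. Ortho regiochemistry is secured by the acetoxy donor, which puts the larger HOMO coefficient on the unsubstituted diene terminus so that it bonds to the β-carbon. The step needs enantio-, endo- and regioselectivity at once; the strongly acidic triflimide-derived catalyst supplies the reactivity a trisubstituted dienophile needs at low temperature, and the ester is the weaker Lewis base and should not compete for boron.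

Step 3
Reactants: 5 methyl 2-[(1S,5R,6S)-5-acetoxy-6-formyl-6-methylcyclohex-3-en-1-yl]acetate
Product: 6 methyl 2-[(1S,5R,6S)-5-acetoxy-6-ethenyl-6-methylcyclohex-3-en-1-yl]acetate
Conditions: Ph3PCH3Br, KN(SiMe3)2, THF, 0 °C; then 5, −78 → 0 °C
Reagents that add atoms: methyltriphenylphosphonium bromide, C[P+](c1ccccc1)(c1ccccc1)c1ccccc1.[Br-]
Why: Wittig methylenation; the aldehyde has no α-hydrogen and is far more electrophilic than the two esters, and removing the formyl group at this point excludes retro-aldol opening when the acetate is cleaved.

Step 4
Reactants: 6 methyl 2-[(1S,5R,6S)-5-acetoxy-6-ethenyl-6-methylcyclohex-3-en-1-yl]acetate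
Product: 7 methyl 2-[(1S,5R,6S)-6-ethenyl-5-hydroxy-6-methylcyclohex-3-en-1-yl]acetate
Conditions: K2CO3 (cat.), MeOH, 0 °C
Reagents that add atoms: none
Why: Transesterification of the acetate; the methyl ester is degenerate under methanolysis, and the hydroxyl and the ester arm are trans so no lactone can form.

Step 5
Reactants: 7 methyl 2-[(1S,5R,6S)-6-ethenyl-5-hydroxy-6-methylcyclohex-3-en-1-yl]acetate
Product: 8 methyl 2-[(1S,5R,6S)-5-(tert-butyldimethylsilyloxy)-6-ethenyl-6-methylcyclohex-3-en-1-yl]acetate
Conditions: TBSOTf, 2,6-lutidine, CH2Cl2, −78 → 0 °C
Reagents that add atoms: tert-butyldimethylsilyl triflate, CC(C)(C)[Si](C)(C)OS(=O)(=O)C(F)(F)F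
Why: Silylation of a hindered secondary alcohol with a silyl triflate; the silyl ether has no enolisable hydrogen and cannot act as an oxygen nucleophile towards the iodide made later.

Step 6
Reactants: 8 methyl 2-[(1S,5R,6S)-5-(tert-butyldimethylsilyloxy)-6-ethenyl-6-methylcyclohex-3-en-1-yl]acetate
Product: 10 methyl 2-[(1S,5R,6S)-5-(tert-butyldimethylsilyloxy)-6-(2-hydroxyethyl)-6-methylcyclohex-3-en-1-yl]acetate, via alkylborane 9 (not isolated)
Conditions: 9-BBN, THF, 0 → 50 °C; then NaBO3·4H2O, H2O, rt
Reagents that add atoms: sodium perborate tetrahydrate (supplies the oxygen), [Na+].[Na+].O[B-]1(O)OO[B-](O)(O)OO1; 9-borabicyclo[3.3.1]nonane (boron unit kept only in 9), B1C2CCCC1CCC2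
Why: Anti-Markovnikov hydroboration–oxidation; 9-BBN strongly prefers a monosubstituted terminal alkene over the cis-disubstituted ring alkene, and perborate oxidises the borane without hydrolysing the ester.

Step 7
Reactants: 10 methyl 2-[(1S,5R,6S)-5-(tert-butyldimethylsilyloxy)-6-(2-hydroxyethyl)-6-methylcyclohex-3-en-1-yl]acetate
Product: 11 methyl 2-[(1S,5R,6S)-5-(tert-butyldimethylsilyloxy)-6-(2-iodoethyl)-6-methylcyclohex-3-en-1-yl]acetate
Conditions: I2, PPh3, imidazole, CH2Cl2, 0 °C → rt
Reagents that add atoms: iodine, II
Why: Appel-type iodination of an unhindered primary alcohol under neutral conditions.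

Step 8
Reactants: 11 methyl 2-[(1S,5R,6S)-5-(tert-butyldimethylsilyloxy)-6-(2-iodoethyl)-6-methylcyclohex-3-en-1-yl]acetate
Product: 12 methyl 7α-(tert-butyldimethylsilyloxy)-7aβ-methyl-2,3,3aα,4,7,7a-hexahydro-1H-indene-3α-carboxylate
Conditions: LiN(iPr)2 (1.2 equiv), THF–DMPU, −78 → −20 °C
Reagents that add atoms: none
Why: Intramolecular ester-enolate alkylation (5-exo-tet) closes ring B, and the trans arms can only give the trans fusion. At C3, A(1,3) strain in the enolate (C3a–H eclipsing the enolate) should put the ester on the α face, which is also the thermodynamic position (trans to C4 and away from the angular methyl).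

Step 9
Reactants: 12 methyl 7α-(tert-butyldimethylsilyloxy)-7aβ-methyl-2,3,3aα,4,7,7a-hexahydro-1H-indene-3α-carboxylate
Product: 13 methyl 7α-(tert-butyldimethylsilyloxy)-7aβ-methyl-4-oxo-2,3,3aα,4,7,7a-hexahydro-1H-indene-3α-carboxylate
Conditions: CrO3, 3,5-dimethylpyrazole, CH2Cl2, −20 °C
Reagents that add atoms: chromium trioxide, O=[Cr](=O)=O
Why: Allylic oxidation of a cyclohexene to the enone; the C4 methylene is the accessible allylic site, whereas C7–H is tertiary and shielded by the quaternary centre and the silyl ether, and the non-basic medium leaves the C3a centre of the product untouched.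

Step 10
Reactants: 13 methyl 7α-(tert-butyldimethylsilyloxy)-7aβ-methyl-4-oxo-2,3,3aα,4,7,7a-hexahydro-1H-indene-3α-carboxylate
Product: 14 methyl 7α-(tert-butyldimethylsilyloxy)-7aβ-methyl-4-oxo-octahydro-1H-indene-3α-carboxylate (3aα-H)
Conditions: H2 (1 atm), Pd/C, EtOAc, rt
Reagents that add atoms: none
Why: Heterogeneous hydrogenation of the enone C=C under neutral conditions; no stereocentre is formed and C3a is not exposed to base.

Step 11
Reactants: 14 methyl 7α-(tert-butyldimethylsilyloxy)-7aβ-methyl-4-oxo-octahydro-1H-indene-3α-carboxylate (3aα-H)
Product: 15 methyl 7α-(tert-butyldimethylsilyloxy)-4β-hydroxy-4α,7aβ-dimethyl-octahydro-1H-indene-3α-carboxylate (3aα-H)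
Conditions: MeMgBr, CeCl3, THF, −78 °C; NH4Cl (aq)
Reagents that add atoms: methylmagnesium bromide, C[Mg]Br
Why: Organocerium addition to the ketone, which suppresses enolisation and spares the ester at low temperature. Axial attack is blocked by the syn-axial C7a methyl, so the methyl group should enter equatorially from the α face and leave the hydroxyl axial and β.

Step 12
Reactants: 15 methyl 7α-(tert-butyldimethylsilyloxy)-4β-hydroxy-4α,7aβ-dimethyl-octahydro-1H-indene-3α-carboxylate (3aα-H)
Product: 16 methyl 4β,7α-dihydroxy-4α,7aβ-dimethyl-octahydro-1H-indene-3α-carboxylate (3aα-H)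
Conditions: HF·pyridine, pyridine, THF, 0 °C → rt
Reagents that add atoms: none
Why: Fluoride-mediated desilylation under buffered, non-basic conditions, so that C3 cannot epimerise towards a lactone with the C4 hydroxyl.

Step 13
Reactants: 16 methyl 4β,7α-dihydroxy-4α,7aβ-dimethyl-octahydro-1H-indene-3α-carboxylate (3aα-H)
Product: 17 methyl 7β-bromo-4β-hydroxy-4α,7aβ-dimethyl-octahydro-1H-indene-3α-carboxylate (3aα-H)
Conditions: CBr4, PPh3, pyridine, toluene, rt → 60 °C
Reagents that add atoms: carbon tetrabromide, BrC(Br)(Br)Br
Why: Appel bromination with SN2 inversion; the axial oxyphosphonium leaving group allows bromide to enter along the equatorial trajectory, the favourable case for a neopentylic ring carbon, and gives the equatorial β bromide. The hindered tertiary alcohol should not be activated under these neutral conditions.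

Step 14
Reactants: 17 methyl 7β-bromo-4β-hydroxy-4α,7aβ-dimethyl-octahydro-1H-indene-3α-carboxylate (3aα-H)
Product: 18 methyl 7β-bromo-4α,7aβ-dimethyl-4β-(triethylsilyloxy)-octahydro-1H-indene-3α-carboxylate (3aα-H)
Conditions: TESOTf, 2,6-lutidine, CH2Cl2, −78 → 0 °C
Reagents that add atoms: triethylsilyl triflate, CC[Si](CC)(CC)OS(=O)(=O)C(F)(F)F
Why: Silylation of the tertiary alcohol with a silyl triflate; the ether keeps this oxygen from consuming the organolithium and from capturing the C1″ cation in step 20 through a six-membered ether.

Step 15
Reactants: 18 methyl 7β-bromo-4α,7aβ-dimethyl-4β-(triethylsilyloxy)-octahydro-1H-indene-3α-carboxylate (3aα-H)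
Product: 19 7β-bromo-N-methoxy-N,4α,7aβ-trimethyl-4β-(triethylsilyloxy)-octahydro-1H-indene-3α-carboxamide (3aα-H)
Conditions: MeNHOMe·HCl, iPrMgCl, THF, −20 → 0 °C
Reagents that add atoms: N,O-dimethylhydroxylamine hydrochloride, CNOC.Cl
Why: Direct aminolysis of the ester by the magnesium amide to the Weinreb amide; C3 already has its thermodynamic configuration, and the equatorial bromide has no anti-periplanar hydrogen for elimination.

Step 16
Reactants: 20 6-methylhept-5-en-2-one
Product: 21 (E)-N′-(6-methylhept-5-en-2-ylidene)-2,4,6-triisopropylbenzenesulfonohydrazide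
Conditions: 2,4,6-triisopropylbenzenesulfonohydrazide, MeOH, HCl (cat.), rt
Reagents that add atoms: 2,4,6-triisopropylbenzenesulfonohydrazide, CC(C)c1cc(C(C)C)c(S(=O)(=O)NN)c(C(C)C)c1
Why: Condensation of a methyl ketone with an arenesulfonyl hydrazide; the bulky aryl group is chosen because it resists ortho-lithiation in the next step.

Step 17
Reactants: 21 (E)-N′-(6-methylhept-5-en-2-ylidene)-2,4,6-triisopropylbenzenesulfonohydrazide, 19 7β-bromo-N-methoxy-N,4α,7aβ-trimethyl-4β-(triethylsilyloxy)-octahydro-1H-indene-3α-carboxamide (3aα-H)
Product: 23 1-[7β-bromo-4α,7aβ-dimethyl-4β-(triethylsilyloxy)-octahydro-1H-inden-3α-yl]-6-methyl-2-methylidenehept-5-en-1-one (3aα-H), via vinyllithium 22 (not isolated)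
Conditions: 21 (2.5 equiv), n-BuLi (2.05 equiv per 21), THF, −78 → 0 °C; then 19, −78 → −40 °C; NH4Cl (aq)
Reagents that add atoms: none
Why: Shapiro reaction; the dianion forms at the methyl group and loses sulfinate and nitrogen to give the 2-lithio-1-alkene, which adds once to the Weinreb amide because the chelated tetrahedral adduct survives until the quench. A vinyllithium does not exchange with the secondary alkyl bromide.

Step 18
Reactants: 23 1-[7β-bromo-4α,7aβ-dimethyl-4β-(triethylsilyloxy)-octahydro-1H-inden-3α-yl]-6-methyl-2-methylidenehept-5-en-1-one (3aα-H)
Product: 24 (1R)-1-[7β-bromo-4α,7aβ-dimethyl-4β-(triethylsilyloxy)-octahydro-1H-inden-3α-yl]-6-methyl-2-methylidenehept-5-en-1-ol (3aα-H)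
Conditions: NaBH4, CeCl3·7H2O, MeOH–THF, −78 °C
Reagents that add atoms: none
Why: Luche 1,2-reduction of the enone; in the Felkin–Anh arrangement the bulky C3a is anti to the incoming hydride and the hydride passes the C3 hydrogen, which should give the (1′R) carbinol, the same sense that governs reduction of 20-oxo steroids.

Step 19
Reactants: 24 (1R)-1-[7β-bromo-4α,7aβ-dimethyl-4β-(triethylsilyloxy)-octahydro-1H-inden-3α-yl]-6-methyl-2-methylidenehept-5-en-1-ol (3aα-H)
Product: 25 tert-butyl carbonate of 24 at the C1′ oxygen
Conditions: NaN(SiMe3)2, THF, −78 °C; Boc2O, −78 → 0 °C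
Reagents that add atoms: di-tert-butyl dicarbonate, CC(C)(C)OC(=O)OC(=O)OC(C)(C)C
Why: Acylation of the sodium alkoxide of a hindered secondary allylic alcohol with Boc anhydride; no stereocentre is touched.

Step 20
Reactants: 25 tert-butyl carbonate of 24 at the C1′ oxygen
Product: 26 spiro cyclic carbonate of the C1′/C1″ diol: (1″R,4″S)-4″-bromo-3″,3″-dimethylcyclohexane spiro-fused at C1″ to a 1,3-dioxolan-2-one whose C1′ (R) carries the 7β-bromo-4α,7aβ-dimethyl-4β-(triethylsilyloxy)hydrindan-3α-yl group
Conditions: 1,3-dibromo-5,5-dimethylhydantoin (0.55 equiv), 3,3′-diaryl-BINOL-derived thiophosphoramide (10 mol %), toluene–CH2Cl2, −90 → −78 °C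
Reagents that add atoms: 1,3-dibromo-5,5-dimethylhydantoin, CC1(C)N(Br)C(=O)N(Br)C1=O
Why: Proposed new method: the chiral thiophosphoramide acts as a Lewis base that takes Br+ from the hydantoin and passes it to the more electron-rich trisubstituted alkene (Si face of the CH carbon gives 4″S); the 1,1-disubstituted alkene then attacks the bromonium ion through its CH2 terminus in a chair (6-endo closure of ring A, bromine equatorial), and the tertiary C1″ cation is captured by the carbonate carbonyl oxygen (5-exo) from the axial direction so that the large C1′ substituent stays equatorial, after which the tert-butyl group leaves as isobutene; the closest known reaction types are the Lewis-base-catalysed enantioselective bromocyclisation of aryl-terminated polyprenoids and the non-enantioselective bromonium cyclisation terminated by tert-butyl carbonates, which have not been combined on a 1,1-disubstituted alkene bearing an allylic carbonate.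

Step 21
Reactants: 26 spiro cyclic carbonate of the C1′/C1″ diol with C4 triethylsilyl ether
Product: 28 (3R,3aS,4R,7S,7aS)-7-bromo-3-{(R)-[(1R,4S)-4-bromo-1-hydroxy-3,3-dimethylcyclohexyl](hydroxy)methyl}-4,7a-dimethyloctahydro-1H-inden-4-ol, via hydroxy carbonate 27 (not isolated)
Conditions: HF·pyridine, pyridine, THF, 0 °C → rt; then K2CO3, MeOH, rt
Reagents that add atoms: none
Why: Fluoride cleaves the tertiary silyl ether while the diol is still masked against acid-promoted pinacol shift, and the basic methanolic quench then methanolyses the cyclic carbonate; the equatorial bromides have no anti-periplanar hydrogen and should survive mild base.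

## Compound list

1 | methacrolein (2-methylprop-2-enal) | CC(=C)C=O | starting material
2 | methyl but-3-enoate | C=CCC(=O)OC | starting material
3 | methyl (E)-4-methyl-5-oxopent-3-enoate | COC(=O)C/C=C(\C)C=O | intermediate
4 | (E)-buta-1,3-dien-1-yl acetate | CC(=O)O/C=C/C=C | starting material
5 | methyl 2-[(1S,5R,6S)-5-acetoxy-6-formyl-6-methylcyclohex-3-en-1-yl]acetate | C[C@@]1(C=O)[C@H](OC(C)=O)C=CC[C@H]1CC(=O)OC | intermediate
6 | methyl 2-[(1S,5R,6S)-5-acetoxy-6-ethenyl-6-methylcyclohex-3-en-1-yl]acetate | C[C@@]1(C=C)[C@H](OC(C)=O)C=CC[C@H]1CC(=O)OC | intermediate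
7 | methyl 2-[(1S,5R,6S)-6-ethenyl-5-hydroxy-6-methylcyclohex-3-en-1-yl]acetate | C[C@@]1(C=C)[C@H](O)C=CC[C@H]1CC(=O)OC | intermediate
8 | methyl 2-[(1S,5R,6S)-5-(tert-butyldimethylsilyloxy)-6-ethenyl-6-methylcyclohex-3-en-1-yl]acetate | C[C@@]1(C=C)[C@H](O[Si](C)(C)C(C)(C)C)C=CC[C@H]1CC(=O)OC | intermediate
9 | B-alkyl-9-borabicyclo[3.3.1]nonane from 8 (boron on the terminal carbon of the former vinyl group) | C[C@@]1(CCB2C3CCCC2CCC3)[C@H](O[Si](C)(C)C(C)(C)C)C=CC[C@H]1CC(=O)OC | intermediate
10 | methyl 2-[(1S,5R,6S)-5-(tert-butyldimethylsilyloxy)-6-(2-hydroxyethyl)-6-methylcyclohex-3-en-1-yl]acetate | C[C@@]1(CCO)[C@H](O[Si](C)(C)C(C)(C)C)C=CC[C@H]1CC(=O)OC | intermediate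
11 | methyl 2-[(1S,5R,6S)-5-(tert-butyldimethylsilyloxy)-6-(2-iodoethyl)-6-methylcyclohex-3-en-1-yl]acetate | C[C@@]1(CCI)[C@H](O[Si](C)(C)C(C)(C)C)C=CC[C@H]1CC(=O)OC | intermediate
12 | methyl 7α-(tert-butyldimethylsilyloxy)-7aβ-methyl-2,3,3aα,4,7,7a-hexahydro-1H-indene-3α-carboxylate (trans-fused) | COC(=O)[C@@H]1CC[C@]2(C)[C@H](O[Si](C)(C)C(C)(C)C)C=CC[C@@H]12 | intermediate
13 | methyl 7α-(tert-butyldimethylsilyloxy)-7aβ-methyl-4-oxo-2,3,3aα,4,7,7a-hexahydro-1H-indene-3α-carboxylate | COC(=O)[C@@H]1CC[C@]2(C)[C@H](O[Si](C)(C)C(C)(C)C)C=CC(=O)[C@@H]12 | intermediate
14 | methyl 7α-(tert-butyldimethylsilyloxy)-7aβ-methyl-4-oxo-octahydro-1H-indene-3α-carboxylate (3aα-H) | COC(=O)[C@@H]1CC[C@]2(C)[C@H](O[Si](C)(C)C(C)(C)C)CCC(=O)[C@@H]12 | intermediate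
15 | methyl 7α-(tert-butyldimethylsilyloxy)-4β-hydroxy-4α,7aβ-dimethyl-octahydro-1H-indene-3α-carboxylate (3aα-H) | COC(=O)[C@@H]1CC[C@]2(C)[C@H](O[Si](C)(C)C(C)(C)C)CC[C@@](C)(O)[C@@H]12 | intermediate
16 | methyl 4β,7α-dihydroxy-4α,7aβ-dimethyl-octahydro-1H-indene-3α-carboxylate (3aα-H) | COC(=O)[C@@H]1CC[C@]2(C)[C@H](O)CC[C@@](C)(O)[C@@H]12 | intermediate
17 | methyl 7β-bromo-4β-hydroxy-4α,7aβ-dimethyl-octahydro-1H-indene-3α-carboxylate (3aα-H) | COC(=O)[C@@H]1CC[C@]2(C)[C@@H](Br)CC[C@@](C)(O)[C@@H]12 | intermediate
18 | methyl 7β-bromo-4α,7aβ-dimethyl-4β-(triethylsilyloxy)-octahydro-1H-indene-3α-carboxylate (3aα-H) | COC(=O)[C@@H]1CC[C@]2(C)[C@@H](Br)CC[C@@](C)(O[Si](CC)(CC)CC)[C@@H]12 | intermediate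
19 | 7β-bromo-N-methoxy-N,4α,7aβ-trimethyl-4β-(triethylsilyloxy)-octahydro-1H-indene-3α-carboxamide (3aα-H) | CON(C)C(=O)[C@@H]1CC[C@]2(C)[C@@H](Br)CC[C@@](C)(O[Si](CC)(CC)CC)[C@@H]12 | intermediate
20 | 6-methylhept-5-en-2-one | CC(C)=CCCC(C)=O | starting material
21 | (E)-N′-(6-methylhept-5-en-2-ylidene)-2,4,6-triisopropylbenzenesulfonohydrazide | CC(C)=CCC/C(C)=N/NS(=O)(=O)c1c(C(C)C)cc(C(C)C)cc1C(C)C | intermediate
22 | (6-methylhepta-1,5-dien-2-yl)lithium | [Li]C(=C)CCC=C(C)C | intermediate
23 | 1-[7β-bromo-4α,7aβ-dimethyl-4β-(triethylsilyloxy)-octahydro-1H-inden-3α-yl]-6-methyl-2-methylidenehept-5-en-1-one (3aα-H) | C=C(CCC=C(C)C)C(=O)[C@@H]1CC[C@]2(C)[C@@H](Br)CC[C@@](C)(O[Si](CC)(CC)CC)[C@@H]12 | intermediate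
24 | (1R)-1-[7β-bromo-4α,7aβ-dimethyl-4β-(triethylsilyloxy)-octahydro-1H-inden-3α-yl]-6-methyl-2-methylidenehept-5-en-1-ol (3aα-H) | C=C(CCC=C(C)C)[C@H](O)[C@@H]1CC[C@]2(C)[C@@H](Br)CC[C@@](C)(O[Si](CC)(CC)CC)[C@@H]12 | intermediate
25 | tert-butyl carbonate of 24 at the C1′ oxygen | C=C(CCC=C(C)C)[C@H](OC(=O)OC(C)(C)C)[C@@H]1CC[C@]2(C)[C@@H](Br)CC[C@@](C)(O[Si](CC)(CC)CC)[C@@H]12 | intermediate
26 | spiro cyclic carbonate of the C1′(R)/C1″(R) diol with (4″S)-bromide in ring A and C4 triethylsilyl ether | CC1(C)C[C@]2(OC(=O)O[C@@H]2[C@@H]3CC[C@]4(C)[C@@H](Br)CC[C@@](C)(O[Si](CC)(CC)CC)[C@@H]34)CC[C@@H]1Br | intermediate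
27 | spiro cyclic carbonate of 26 with free C4 hydroxyl | CC1(C)C[C@]2(OC(=O)O[C@@H]2[C@@H]3CC[C@]4(C)[C@@H](Br)CC[C@@](C)(O)[C@@H]34)CC[C@@H]1Br | intermediate
28 | (3R,3aS,4R,7S,7aS)-7-bromo-3-{(R)-[(1R,4S)-4-bromo-1-hydroxy-3,3-dimethylcyclohexyl](hydroxy)methyl}-4,7a-dimethyloctahydro-1H-inden-4-ol (CNP0193924.1) | CC1(C)C[C@@](O)([C@H](O)[C@@H]2CC[C@]3(C)[C@@H](Br)CC[C@@](C)(O)[C@@H]23)CC[C@@H]1Br | target

## Step count and least certain steps

Total: 21 steps. Longest linear sequence: 20 steps (steps 1–15 and 17–21, from 1 and 2); step 16 is the one-step side branch.

Step 20 (Proposed new method).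
- What may go wrong: the allylic carbonate lowers the nucleophilicity of the 1,1-disubstituted alkene, so proton loss from the bromonium or the cation could overtake ring closure. Face discrimination at the remote alkene could be insufficient. Equatorial instead of axial capture at C1″ would give the wrong ring A diastereomer.
- Fallback (known chemistry): setting out from 25, the achiral reagent Et2SBr·SbCl5Br (BDSB) in MeNO2 at low temperature, which is established for carbonate-terminated bromonium cyclisations, would effect the same closure without facial control. Because the hydrindane is a single enantiomer, 26 and its ring A diastereomer, the (1″S,4″R)-spiro carbonate F1, are diastereomers and can be separated by chromatography. The route is rejoined at 26.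

Step 2 (key step).
- What may go wrong: the trisubstituted, ester-bearing dienophile may react slowly, so that acid-promoted decomposition of the acetoxydiene, migration of the enal double bond towards the ester, or erosion of endo selectivity and of enantioselectivity becomes competitive.
- Fallback: setting out from 3, auxiliary control replaces catalyst control. The chiral diene (E)-buta-1,3-dien-1-yl (S)-2-methoxy-2-phenylacetate F2 (from crotonaldehyde and the O-methylmandeloyl chloride; the antipode is taken if the shielding model requires it) is combined with 3 under BF3·OEt2. The mandelate adduct F3 is freed from its diastereomer by chromatography or crystallisation and methylenated as in step 3 to the vinyl mandelate F4. Methanolysis (K2CO3, MeOH) returns to the route at 7.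

Step 13.
- What may go wrong: backside attack at the neopentylic C7 is slow, so anti elimination towards C6, migration of the anti-periplanar C7a methyl group, or dehydration of the tertiary alcohol can compete.
- Fallback: setting out from 16, the C–Br bond is made without substitution. Oxidation (Dess–Martin periodinane) gives the C7 ketone F5, and hydrazine gives the hydrazone F6. Bromination–dediazoniation in the manner of the Barton vinyl halide synthesis (N-bromosuccinimide, a guanidine base) gives the vinyl bromide F7. Hydrogen-atom-transfer hydrogenation (Mn(dpm)3, PhSiH3, t-BuOOH, i-PrOH) should deliver hydrogen to the α-bromo radical from the α face, away from the angular methyl, and return to the route at 17.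

Step 9.
- What may go wrong: oxygen may be delivered to the transposed terminus (C6), hydrogen may be abstracted at the silyloxy-bearing C7, or the product enone may epimerise at C3a.
- Fallback: setting out from 12, SeO2 (cat.) with t-BuOOH hydroxylates by an ene reaction and [2,3]-shift, which returns oxygen to the carbon that lost hydrogen, giving the C4 allylic alcohol F8 (either epimer). Oxidation with Dess–Martin periodinane rejoins the route at 13.

Step 18.
- What may go wrong: facial selectivity of hydride delivery may be too low with a small hydride, or conjugate reduction of the α-methylene ketone may intervene.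
- Fallback: setting out from 23, reagent control replaces substrate control. Corey–Bakshi–Shibata reduction with the oxazaborolidine antipode that reinforces the Felkin–Anh sense, with catecholborane, returns to the route at 24 and makes no new compound.

## Further compounds

F1 | step 20 | (1″S,4″R) ring A diastereomer of 26 | CC1(C)C[C@@]2(OC(=O)O[C@@H]2[C@@H]3CC[C@]4(C)[C@@H](Br)CC[C@@](C)(O[Si](CC)(CC)CC)[C@@H]34)CC[C@H]1Br
F2 | step 2 | (E)-buta-1,3-dien-1-yl (S)-2-methoxy-2-phenylacetate | CO[C@@H](c1ccccc1)C(=O)O/C=C/C=C
F3 | step 2 | (S)-O-methylmandelate analogue of 5 | C[C@@]1(C=O)[C@H](OC(=O)[C@@H](OC)c2ccccc2)C=CC[C@H]1CC(=O)OC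
F4 | step 2 | (S)-O-methylmandelate analogue of 6 | C[C@@]1(C=C)[C@H](OC(=O)[C@@H](OC)c2ccccc2)C=CC[C@H]1CC(=O)OC
F5 | step 13 | methyl 4β-hydroxy-4α,7aβ-dimethyl-7-oxo-octahydro-1H-indene-3α-carboxylate (3aα-H) | COC(=O)[C@@H]1CC[C@]2(C)C(=O)CC[C@@](C)(O)[C@@H]12
F6 | step 13 | hydrazone of F5 at C7 | COC(=O)[C@@H]1CC[C@]2(C)C(=NN)CC[C@@](C)(O)[C@@H]12
F7 | step 13 | methyl 7-bromo-4β-hydroxy-4α,7aβ-dimethyl-2,3,3aα,4,5,7a-hexahydro-1H-indene-3α-carboxylate | COC(=O)[C@@H]1CC[C@]2(C)C(Br)=CC[C@@](C)(O)[C@@H]12
F8 | step 9 | methyl 7α-(tert-butyldimethylsilyloxy)-4-hydroxy-7aβ-methyl-2,3,3aα,4,7,7a-hexahydro-1H-indene-3α-carboxylate (C4 epimer not defined) | COC(=O)[C@@H]1CC[C@]2(C)[C@H](O[Si](C)(C)C(C)(C)C)C=CC(O)[C@@H]12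
F0 | step 18 | none | none
A1 | alternative 1 | ring A bromide with spiro cyclic carbonate (identical with 26) | CC1(C)C[C@]2(OC(=O)O[C@@H]2[C@@H]3CC[C@]4(C)[C@@H](Br)CC[C@@](C)(O[Si](CC)(CC)CC)[C@@H]34)CC[C@@H]1Br
A2 | alternative 1 | open dienyl tert-butyl carbonate (identical with 25) | C=C(CCC=C(C)C)[C@H](OC(=O)OC(C)(C)C)[C@@H]1CC[C@]2(C)[C@@H](Br)CC[C@@](C)(O[Si](CC)(CC)CC)[C@@H]12
A3 | alternative 2 | trans-hydrindene methyl ester | COC(=O)[C@@H]1C=C[C@]2(C)C3(OCCO3)CC[C@@](C)(O[Si](CC)(CC)CC)[C@@H]12
A4 | alternative 2 | α′-diazo enone of the trans-decalin | [N-]=[N+]=C1C(=O)C=C[C@]2(C)C3(OCCO3)CC[C@@](C)(O[Si](CC)(CC)CC)[C@@H]12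
A5 | alternative 2 | (S)-Wieland–Miescher ketone | C[C@]12CCC(=O)C=C1CCCC2=O
A6 | alternative 3 | trans-hydrindanone with exocyclic methylene | C=C1CCC(=O)[C@@]2(C)CC[C@@H](CO[Si](C)(C)C(C)(C)C)[C@H]12
A7 | alternative 3 | cyclopentane carrying the trimethylsilyl enol ether and the 2-substituted allylsilane | C=C(O[Si](C)(C)C)[C@@]1(C)CC[C@@H](CO[Si](C)(C)C(C)(C)C)[C@@H]1C(=C)C[Si](C)(C)C
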